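**Plan**
1. Retrosynthetic cuts, in order: the C1–aryl bond (Weinreb amide + aryllithium), the C5–C6 sp3–sp2 bond (primary alkylboronate + E-alkenyl iodide), then within the fragments C2–C3 (Johnson–Claisen) and C7–CH3 (carboalumination). C1 is the ketone carbon and C3 the quaternary carbon.
2. Enabling feature: C3 carries an intact vinyl group and the C4–C5 ethylene arm that ends at alkene carbon C6, which is a second vinyl group in hydro-alkenylated form. C3 therefore maps onto an achiral gem-divinyl carbon; the benzene ring is purchased and no ring is formed.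
3. Forward: a C6 divinyl Weinreb amide (steps 1–3) and a C9 E-alkenyl iodide (steps 4–5) are joined at C5–C6 in step 6; the MOM-protected aryl unit (step 7) is attached at C1 (step 8) and the phenols are released (step 9).
4. Stereochemistry: the single stereocentre C3 (R) arises in step 6 by ligand-controlled choice between the two enantiotopic vinyl groups. The 6E geometry comes from syn-carboalumination in step 5 and is retained in the coupling.

Key step: step 6

Assumption: which antipode of the TADDOL-derived phenyl phosphite (written L* below) delivers the 3R series cannot be predicted with confidence. It is to be fixed in the first screening runs; both antipodes are accessible from the two tartaric acids.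

**Step 1**
Reactants: 1 (Z)-3-methylpent-2-en-4-yn-1-ol
Product: 2 (Z)-3-methylpenta-2,4-dien-1-ol
Conditions: H2 (1 atm), Pd/CaCO3 poisoned with Pb(OAc)2 (Lindlar catalyst), quinoline, EtOAc, 0 °C to rt, stopped after one equivalent of H2
Reagents that add atoms: none
Why: Lindlar semihydrogenation: the alkyne binds the lead- and quinoline-poisoned palladium surface far more strongly than the diene it becomes, so syn delivery of one equivalent of H2 should stop at the vinyl group and leave the trisubstituted alkene and the alcohol untouched; no stereocentre is formed.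

**Step 2**
Reactants: 2 (Z)-3-methylpenta-2,4-dien-1-ol; 3 triethyl orthoacetate
Product: 5 ethyl 3-methyl-3-vinylpent-4-enoate, via ketene acetal 4 (not isolated)
Conditions: 3 (excess), EtCO2H (cat.), 140 °C, EtOH distilled off
Reagents that add atoms: none
Why: Johnson–Claisen rearrangement: acid-catalysed exchange with the orthoester gives ketene acetal 4, whose [3,3]-sigmatropic shift forms the C2–C3 bond at the disubstituted alkene terminus and turns it into a quaternary carbon carrying two identical vinyl groups, so the product is achiral and the geometry of 2 is of no consequence.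

**Step 3**
Reactants: 5 ethyl 3-methyl-3-vinylpent-4-enoate
Product: 6 N-methoxy-N,3-dimethyl-3-vinylpent-4-enamide
Conditions: MeNH(OMe)·HCl, i-PrMgCl, THF, −20 to 0 °C; then 1 M aq HCl
Reagents that add atoms: N,O-dimethylhydroxylamine hydrochloride, CNOC.Cl
Why: Weinreb amidation of an ester with the chloromagnesium amide made from MeNH(OMe)·HCl and i-PrMgCl: the amide anion attacks the unhindered ester carbonyl, the magnesium-chelated tetrahedral adduct does not react further, and the vinyl groups are inert.

**Step 4**
Reactants: 7 6-methylhept-5-en-2-one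
Product: 9 6-methylhept-5-en-1-yne, via enol phosphate 8 (not isolated)
Conditions: LiN(i-Pr)2, THF, −78 °C; ClP(O)(OEt)2, −78 °C to rt; then LiN(i-Pr)2 (2.2 equiv), −78 °C to rt; H2O
Reagents that add atoms: none
Why: Methyl ketone to terminal alkyne conversion through an enol phosphate: kinetic deprotonation at the methyl group, O-phosphorylation and amide-induced β-elimination of diethyl phosphate give the alkyne, which is held as its lithium acetylide until the quench; the trisubstituted alkene does not take part.

**Step 5**
Reactants: 9 6-methylhept-5-en-1-yne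
Product: 11 (E)-1-iodo-2,6-dimethylhepta-1,5-diene, via alkenylalane 10 (not isolated)
Conditions: AlMe3, Cp2ZrCl2 (cat.), CH2Cl2, 0 °C to rt; then I2, THF, −30 to 0 °C
Reagents that add atoms: trimethylaluminium, C[Al](C)C; iodine, II
Why: Negishi zirconium-catalysed carboalumination followed by iodinolysis: methyl and aluminium add syn across the terminal alkyne with aluminium at the terminus, and iodine replaces aluminium with retention, which fixes the E geometry of the trisubstituted alkenyl iodide.

**Step 6**
Reactants: 6 N-methoxy-N,3-dimethyl-3-vinylpent-4-enamide; 11 (E)-1-iodo-2,6-dimethylhepta-1,5-diene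
Product: 13 (3R,6E)-N-methoxy-N,3,7,11-tetramethyl-3-vinyldodeca-6,10-dienamide, via alkylboronate 12 (not isolated)
Conditions: [Rh(nbd)2]BF4 (2 mol%), L* (4 mol%), pinacolborane (1.1 equiv), THF, 40 °C; then degassed aq KOH (Ar sparge), 11, Pd(OAc)2 (5 mol%), RuPhos (10 mol%), THF/H2O, 70 °C
Reagents that add atoms: none
Why: Proposed new method: the Weinreb carbonyl of 6 binds the cationic monovalent rhodium–phosphite complex, pinacolborane adds oxidatively to give a trivalent hydrido(boryl)rhodium species, one vinyl group inserts into Rh–H with rhodium at the terminal carbon C5 and C–B reductive elimination releases primary boronate 12; after hydroxide activation the boronate transmetalates to the alkenylpalladium iodide (divalent palladium) formed from 11 and zerovalent palladium, and reductive elimination forges C5–C6. The closest known reaction types are carbonyl-directed rhodium-catalysed asymmetric hydroboration of unsaturated amides with [Rh(nbd)2]BF4/phosphite catalysts, catalytic desymmetrisation of prochiral dienes, and B-alkyl Suzuki–Miyaura coupling of primary pinacol boronates with alkenyl halides under Pd(OAc)2/RuPhos. No ring is closed. The only new stereocentre, C3, is fixed by the chiral ligand, which makes the two vinyl groups diastereotopic in the amide-bound complex and lets only one of them reach the Rh–H bond. The step needs enantiotopic-group, regio-, mono-addition and alkene-geometry selectivity: the quaternary neighbour C3 blocks the internal carbon C4 and sends boron to C5, limiting pinacolborane keeps one vinyl group intact while a mono-adduct of the wrong sense should be consumed faster to a separable bis-adduct, and oxidative addition and reductive elimination at palladium retain the E geometry of 11. No carbon radical arises at C4 or C5, so 1,2-vinyl migration is not a concern.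

**Step 7**
Reactants: 14 4-bromoresorcinol
Product: 15 1-bromo-2,4-bis(methoxymethoxy)benzene
Conditions: MOMCl, i-Pr2NEt, CH2Cl2, 0 °C to rt
Reagents that add atoms: chloromethyl methyl ether, COCCl
Why: Williamson-type acetal ether formation (MOM protection) of both phenols: the MOM groups withstand organolithium reagents, and the ortho one stabilises the aryllithium of the next step by chelation.

**Step 8**
Reactants: 13 (3R,6E)-N-methoxy-N,3,7,11-tetramethyl-3-vinyldodeca-6,10-dienamide; 15 1-bromo-2,4-bis(methoxymethoxy)benzene
Product: 18 (3R,6E)-1-[2,4-bis(methoxymethoxy)phenyl]-3,7,11-trimethyl-3-vinyldodeca-6,10-dien-1-one, via aryllithium 16 (not isolated), via tetrahedral lithium adduct 17 (not isolated)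
Conditions: 15, n-BuLi, THF, −78 °C; then 13, −78 to 0 °C; H2O
Reagents that add atoms: none
Why: Bromine–lithium exchange followed by Weinreb ketone synthesis: the aryllithium adds once to the amide to give the chelated tetrahedral adduct 17, which collapses to the ketone only on aqueous quench, and the quaternary stereocentre C3, having no acidic hydrogen, cannot epimerise.

**Step 9**
Reactants: 18 (3R,6E)-1-[2,4-bis(methoxymethoxy)phenyl]-3,7,11-trimethyl-3-vinyldodeca-6,10-dien-1-one
Product: 19 (3R,6E)-1-(2,4-dihydroxyphenyl)-3,7,11-trimethyl-3-vinyldodeca-6,10-dien-1-one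
Conditions: 2 M aq HCl, MeOH, 40 °C
Reagents that add atoms: none
Why: Acid-catalysed acetal methanolysis (MOM removal): the aryl MOM ethers, the ortho one assisted by the neighbouring carbonyl, are cleaved by dilute HCl in methanol under conditions too mild to protonate the trisubstituted alkenes appreciably, and C3 is untouched.

**Compound list**
1 | (Z)-3-methylpent-2-en-4-yn-1-ol | C#C/C(C)=C\CO | starting material
2 | (Z)-3-methylpenta-2,4-dien-1-ol | C=C/C(C)=C\CO | intermediate
3 | triethyl orthoacetate | CCOC(C)(OCC)OCC | starting material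
4 | (Z)-5-[(1-ethoxyethenyl)oxy]-3-methylpenta-1,3-diene (ketene acetal) | C=C(OCC)OC/C=C(C)\C=C | intermediate
5 | ethyl 3-methyl-3-vinylpent-4-enoate | CCOC(=O)CC(C)(C=C)C=C | intermediate
6 | N-methoxy-N,3-dimethyl-3-vinylpent-4-enamide | CON(C)C(=O)CC(C)(C=C)C=C | intermediate
7 | 6-methylhept-5-en-2-one | CC(=O)CCC=C(C)C | starting material
8 | diethyl 6-methylhepta-1,5-dien-2-yl phosphate (enol phosphate) | C=C(CCC=C(C)C)OP(=O)(OCC)OCC | intermediate
9 | 6-methylhept-5-en-1-yne | C#CCCC=C(C)C | intermediate
10 | (E)-(2,6-dimethylhepta-1,5-dien-1-yl)dimethylalane | C[Al](C)/C=C(\C)CCC=C(C)C | intermediate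
11 | (E)-1-iodo-2,6-dimethylhepta-1,5-diene | I/C=C(\C)CCC=C(C)C | intermediate
12 | (3R)-N-methoxy-N,3-dimethyl-3-[2-(4,4,5,5-tetramethyl-1,3,2-dioxaborolan-2-yl)ethyl]pent-4-enamide | C=C[C@](C)(CCB1OC(C)(C)C(C)(C)O1)CC(=O)N(C)OC | intermediate
13 | (3R,6E)-N-methoxy-N,3,7,11-tetramethyl-3-vinyldodeca-6,10-dienamide | C=C[C@](C)(CC/C=C(\C)CCC=C(C)C)CC(=O)N(C)OC | intermediate
14 | 4-bromoresorcinol (4-bromobenzene-1,3-diol) | Oc1ccc(Br)c(O)c1 | starting material
15 | 1-bromo-2,4-bis(methoxymethoxy)benzene | COCOc1ccc(Br)c(OCOC)c1 | intermediate
16 | 2,4-bis(methoxymethoxy)phenyllithium | [Li]c1ccc(OCOC)cc1OCOC | intermediate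
17 | lithium (3R,6E)-1-[2,4-bis(methoxymethoxy)phenyl]-1-[methoxy(methyl)amino]-3,7,11-trimethyl-3-vinyldodeca-6,10-dien-1-olate (either configuration at C1) | C=C[C@](C)(CC/C=C(\C)CCC=C(C)C)CC(O[Li])(N(C)OC)c1ccc(OCOC)cc1OCOC | intermediate
18 | (3R,6E)-1-[2,4-bis(methoxymethoxy)phenyl]-3,7,11-trimethyl-3-vinyldodeca-6,10-dien-1-one | C=C[C@](C)(CC/C=C(\C)CCC=C(C)C)CC(=O)c1ccc(OCOC)cc1OCOC | intermediate
19 | (3R,6E)-1-(2,4-dihydroxyphenyl)-3,7,11-trimethyl-3-vinyldodeca-6,10-dien-1-one | C=C[C@](C)(CC/C=C(\C)CCC=C(C)C)CC(=O)c1ccc(O)cc1O | target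

**Step count**
Total steps: 9. Longest linear sequence: 6 steps (steps 1, 2, 3, 6, 8, 9).

**Steps most likely to fail**

1. Step 6. The two enantiotopic vinyl groups may be discriminated insufficiently, carbonyl direction may deliver boron to the internal carbon C4, or transmetalation of the pinacol boronate may be slow. The fallback uses known chemistry, sets out from 6 and 11 and returns at 13. Amide 6 would be hydroborated at one vinyl group with a slight deficit of 9-borabicyclo[3.3.1]nonane (THF, 0 °C to rt), which adds only at the terminal carbon, to give racemic N-methoxy-N,3-dimethyl-3-[2-(9-borabicyclo[3.3.1]nonan-9-yl)ethyl]pent-4-enamide F1. B-alkyl Suzuki–Miyaura coupling of this borane with 11 (PdCl2(dppf), aq K3PO4, THF/DMF, rt to 50 °C) should give racemic (6E)-N-methoxy-N,3,7,11-tetramethyl-3-vinyldodeca-6,10-dienamide F2. Preparative chromatography on a polysaccharide chiral stationary phase would then separate 13 from its enantiomer (3S,6E)-N-methoxy-N,3,7,11-tetramethyl-3-vinyldodeca-6,10-dienamide F3, the stereocentre thus coming from resolution.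

2. Step 9. Protonation of the two trisubstituted alkenes during acetal cleavage could lead to hydration, methanol addition or cation–olefin cyclisation. The fallback sets out from 14 and 13 and returns at 19, replacing acid-labile by palladium-labile protection. Bromoresorcinol 14 would be allylated (allyl bromide, K2CO3, acetone, reflux) to 2,4-bis(allyloxy)-1-bromobenzene F4. Bromine–lithium exchange (n-BuLi, THF, −78 °C) gives 2,4-bis(allyloxy)phenyllithium F5, which adds to 13 through lithium (3R,6E)-1-[2,4-bis(allyloxy)phenyl]-1-[methoxy(methyl)amino]-3,7,11-trimethyl-3-vinyldodeca-6,10-dien-1-olate F6. Aqueous quench gives (3R,6E)-1-[2,4-bis(allyloxy)phenyl]-3,7,11-trimethyl-3-vinyldodeca-6,10-dien-1-one F7. Allyl transfer to morpholine catalysed by Pd(PPh3)4 (THF, rt) should then release 19 under neutral conditions that leave the alkenes alone.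

3. Step 1. Reduction may run past the diene stage, and the volatile, polymerisation-prone dienol may be lost on isolation. The fallback sets out from 1 and 3 and returns at 5, inverting the order so that no conjugated dienol is handled and no hydrogen gas is used. Johnson–Claisen rearrangement of enynol 1 with 3 (EtCO2H cat., 140 °C) would proceed through (Z)-5-[(1-ethoxyethenyl)oxy]-3-methylpent-3-en-1-yne F8 to racemic ethyl 3-ethynyl-3-methylpent-4-enoate F9. Hydrozirconation of the terminal alkyne with Cp2Zr(H)Cl (THF, rt), which is faster than reaction at the hindered vinyl group or the ester, gives ethyl (E)-5-[chlorobis(cyclopentadienyl)zirconio]-3-methyl-3-vinylpent-4-enoate F10. Protonolysis with water delivers 5, in which the transient stereocentre of the ethynyl ester has vanished.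

**Further compounds**
F1 | step 6 | racemic N-methoxy-N,3-dimethyl-3-[2-(9-borabicyclo[3.3.1]nonan-9-yl)ethyl]pent-4-enamide | C=CC(C)(CCB1C2CCCC1CCC2)CC(=O)N(C)OC
F2 | step 6 | racemic (6E)-N-methoxy-N,3,7,11-tetramethyl-3-vinyldodeca-6,10-dienamide | C=CC(C)(CC/C=C(\C)CCC=C(C)C)CC(=O)N(C)OC
F3 | step 6 | (3S,6E)-N-methoxy-N,3,7,11-tetramethyl-3-vinyldodeca-6,10-dienamide | C=C[C@@](C)(CC/C=C(\C)CCC=C(C)C)CC(=O)N(C)OC
F4 | step 9 | 2,4-bis(allyloxy)-1-bromobenzene | C=CCOc1ccc(Br)c(OCC=C)c1
F5 | step 9 | 2,4-bis(allyloxy)phenyllithium | [Li]c1ccc(OCC=C)cc1OCC=C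
F6 | step 9 | lithium (3R,6E)-1-[2,4-bis(allyloxy)phenyl]-1-[methoxy(methyl)amino]-3,7,11-trimethyl-3-vinyldodeca-6,10-dien-1-olate | C=C[C@](C)(CC/C=C(\C)CCC=C(C)C)CC(O[Li])(N(C)OC)c1ccc(OCC=C)cc1OCC=C
F7 | step 9 | (3R,6E)-1-[2,4-bis(allyloxy)phenyl]-3,7,11-trimethyl-3-vinyldodeca-6,10-dien-1-one | C=C[C@](C)(CC/C=C(\C)CCC=C(C)C)CC(=O)c1ccc(OCC=C)cc1OCC=C
F8 | step 1 | (Z)-5-[(1-ethoxyethenyl)oxy]-3-methylpent-3-en-1-yne | C=C(OCC)OC/C=C(C)\C#C
F9 | step 1 | racemic ethyl 3-ethynyl-3-methylpent-4-enoate | C#CC(C)(C=C)CC(=O)OCC
F10 | step 1 | ethyl (E)-5-[chlorobis(cyclopentadienyl)zirconio]-3-methyl-3-vinylpent-4-enoate | CCOC(=O)CC(C)(C=C)/C=C/[Zr](Cl)(C1C=CC=C1)C1C=CC=C1
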